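**Strategy**

Ring B of the target is a cyclohexenone in which the ketone carbon C8 (eremophilane numbering) sits between the enone CH C9 and the future enol carbon C7, opposite the methyl-bearing quaternary fusion carbon C5. This maps onto a rhodium-catalysed carbonylative [3+2+1] cycloaddition: C5–C6–C7 from a 1-methylcyclopropyl group, C9≡C10 from a terminal alkyne, C8 from CO. One operation forges C7–C8, C8–C9 and C5–C10, closes both rings and sets the quaternary centre. The precursor is an acyclic (Z)-enyne carrying the cyclopropane, the C4 methyl and a C3-epi silyl ether; C3 is inverted afterwards by Mitsunobu esterification with the side-chain acid and C7 is then oxidised to the diosphenol.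

Key step: step 7

Remark: locants C1–C10 in the Why lines follow eremophilane numbering (C3 ester carbon, C4 and C5 methyl-bearing carbons, ring B = C5–C10 with C8 the ketone and C7 the enol carbon, ring A = C10, C1–C5).

Assumption: the facial sense of the two organocatalysts (steps 3 and 9) is taken from the accepted transition-state models; if either proves opposite, its antipode is used.

**Route**

Step 1
Reactants: 1 (Z)-2-bromobut-2-ene
Product: 4 (Z)-4,4,5,5-tetramethyl-2-(2-methylbut-2-en-1-yl)-1,3,2-dioxaborolane, via alkenyllithium 2 (not isolated), via boronate complex 3 (not isolated)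
Conditions: t-BuLi (2 equiv), Et2O, −78 °C; then ClCH2B(pin), −78 °C to rt
Reagents that add atoms: 2-(chloromethyl)-4,4,5,5-tetramethyl-1,3,2-dioxaborolane, ClCB1OC(C)(C)C(C)(C)O1
Why: Bromine–lithium exchange on the alkenyl bromide is stereoretentive, and the alkenyllithium adds to boron to give an ate complex whose 1,2-metallate shift (Matteson homologation) expels chloride with retention of alkene geometry, giving the (Z)-γ-methyl allylboronate needed for a syn crotylation.

Step 2
Reactants: 5 ethyl (Z)-3-iodoprop-2-enoate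
Product: 7 (Z)-3-iodoprop-2-enal, via aluminium hemiacetal 6 (not isolated)
Conditions: i-Bu2AlH (1.05 equiv), CH2Cl2, −78 °C; aqueous Rochelle salt; crude aldehyde used at once
Reagents that add atoms: none
Why: Partial ester reduction with i-Bu2AlH at −78 °C stops at the aluminium hemiacetal, which collapses to the aldehyde only on work-up, and immediate use of the crude (Z)-iodoenal limits Z-to-E drift.

Step 3
Reactants: 7 (Z)-3-iodoprop-2-enal; 4 (Z)-4,4,5,5-tetramethyl-2-(2-methylbut-2-en-1-yl)-1,3,2-dioxaborolane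
Product: 9 (1Z,3S,4R)-1-iodo-4,5-dimethylhexa-1,5-dien-3-ol, via borate ester 8 (not isolated)
Conditions: (S)-TRIP [3,3′-bis(2,4,6-triisopropylphenyl)-1,1′-binaphthyl-2,2′-diyl hydrogen phosphate] (5 mol %), 4 Å molecular sieves, toluene, −30 °C; aqueous work-up
Reagents that add atoms: none
Why: Chiral-phosphoric-acid-catalysed allylboration runs through a closed chair (Zimmerman–Traxler) transition state, so the (Z)-boronate should give the 3,4-syn alcohol, while the (S)-acid, hydrogen-bonded to a boronate oxygen, should expose the Si face of the aldehyde and so fix the absolute configuration of C3 and C4.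

Step 4
Reactants: 9 (1Z,3S,4R)-1-iodo-4,5-dimethylhexa-1,5-dien-3-ol
Product: 10 tert-butyl{[(1Z,3S,4R)-1-iodo-4,5-dimethylhexa-1,5-dien-3-yl]oxy}dimethylsilane
Conditions: t-BuMe2SiOTf, 2,6-lutidine, CH2Cl2, −78 to 0 °C
Reagents that add atoms: tert-butyldimethylsilyl trifluoromethanesulfonate, CC(C)(C)[Si](C)(C)OS(=O)(=O)C(F)(F)F
Why: Silyl triflate/lutidine silylation of a hindered secondary alcohol is standard and removes the hydroxyl group that would otherwise direct a zinc carbenoid to the neighbouring iodoalkene.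

Step 5
Reactants: 10 tert-butyl{[(1Z,3S,4R)-1-iodo-4,5-dimethylhexa-1,5-dien-3-yl]oxy}dimethylsilane
Product: 11 tert-butyl{[(1Z,3S,4R)-1-iodo-4-(1-methylcyclopropyl)pent-1-en-3-yl]oxy}dimethylsilane
Conditions: Et2Zn, CF3CO2H, CH2I2, CH2Cl2, 0 °C to rt
Reagents that add atoms: diiodomethane, ICI
Why: Simmons–Smith cyclopropanation with the electrophilic carbenoid CF3CO2ZnCH2I should select the electron-rich 1,1-disubstituted alkene over the electron-poor iodoalkene, and no stereocentre arises because C5 then carries two identical ring CH2 groups.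

Step 6
Reactants: 11 tert-butyl{[(1Z,3S,4R)-1-iodo-4-(1-methylcyclopropyl)pent-1-en-3-yl]oxy}dimethylsilane
Product: 12 tert-butyldimethyl{[(3Z,5R,6R)-6-(1-methylcyclopropyl)hept-3-en-1-yn-5-yl]oxy}silane
Conditions: HC≡CMgBr, ZnBr2, Pd(PPh3)4 (5 mol %), THF, 0 °C to rt
Reagents that add atoms: ethynylmagnesium bromide, C#C[Mg]Br
Why: Negishi coupling of an alkenyl iodide with ethynylzinc bromide under zerovalent palladium catalysis is stereoretentive and delivers the terminal (Z)-enyne directly.

Step 7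
Reactants: 12 tert-butyldimethyl{[(3Z,5R,6R)-6-(1-methylcyclopropyl)hept-3-en-1-yn-5-yl]oxy}silane
Product: 13 (4aR,5R,6R)-6-[(tert-butyldimethylsilyl)oxy]-4a,5-dimethyl-4,4a,5,6-tetrahydronaphthalen-2(3H)-one
Conditions: [Rh(CO)2Cl]2 (10 mol %), CO (1 atm), p-xylene, 130 °C
Reagents that add atoms: carbon monoxide, [C-]#[O+]
Why: The alkyne binds monovalent rhodium and guides it into the proximal cyclopropane bond C5–C7 to give a rhodacyclobutane, the alkyne inserts into Rh–C5 (C5–C10), CO inserts, and reductive elimination joins C7–C8–C9. The closest known reaction type is the rhodium-catalysed carbonylative [3+2+1] cycloaddition of alkyne-tethered cyclopropanes (homologous Pauson–Khand reaction). Ring A closes through the (Z)-ene tether as a six-membered ring, exo with respect to the alkyne (C9 stays outside ring A), and ring B closes by reductive elimination from a seven-membered acyl rhodacycle. The only new stereocentre is C5, fixed by which of the two diastereotopic C5–CH2 bonds is cut, under control of the pre-set C3 and C4 centres through a chair-like ring A transition state. There the angular methyl must be axial because C6 is held near the plane of the nascent C9=C10 bond, so the path with C4-methyl and C3-silyloxy both equatorial should win and place the C5 methyl cis to the C4 methyl, whereas the other path would need C4-methyl axial and the silyloxy group syn-axial to the angular methyl; this is why the C3-epi series is used. The step also needs proximal rather than distal bond insertion and CO incorporation rather than carbonyl-free [3+2] closure, which alkyne chelation through the short rigid tether and the CO atmosphere should secure.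

Step 8
Reactants: 13 (4aR,5R,6R)-6-[(tert-butyldimethylsilyl)oxy]-4a,5-dimethyl-4,4a,5,6-tetrahydronaphthalen-2(3H)-one
Product: 14 (4aR,5R,6R)-6-hydroxy-4a,5-dimethyl-4,4a,5,6-tetrahydronaphthalen-2(3H)-one
Conditions: HF·pyridine, pyridine, THF, 0 °C to rt
Reagents that add atoms: none
Why: Mildly acidic fluoride cleaves the silyl ether without enolising the dienone and frees the C3 alcohol for inversion.

Step 9
Reactants: 15 butanal
Product: 17 ethyl (2E,4E,6R)-6-(hydroxymethyl)octa-2,4-dienoate, via hydroxy aldehyde 16 (not isolated)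
Conditions: (R)-2-[diphenyl(trimethylsilyloxy)methyl]pyrrolidine (10 mol %), 37 % aq. CH2O, pH 7 phosphate buffer, toluene, rt; organic phase dried, then Ph3P=CH–CH=CH–CO2Et, CH2Cl2, 0 °C to rt; then I2 (2 mol %), daylight
Reagents that add atoms: formaldehyde, C=O; ethyl (2E)-4-(triphenyl-λ5-phosphanylidene)but-2-enoate, CCOC(=O)/C=C/C=P(c1ccccc1)(c1ccccc1)c1ccccc1
Why: In this enamine-catalysed α-hydroxymethylation the diarylprolinol silyl ether shields one face of the E-enamine so that formaldehyde should give the (S)-aldehyde, which is trapped in the same pot by a neutral Wittig reaction with the stabilised vinylogous ylide before it can racemise or dehydrate, iodine then equilibrating the new double bond to E.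

Step 10
Reactants: 17 ethyl (2E,4E,6R)-6-(hydroxymethyl)octa-2,4-dienoate
Product: 18 ethyl (2E,4E,6R)-6-{[(tert-butyldimethylsilyl)oxy]methyl}octa-2,4-dienoate
Conditions: t-BuMe2SiCl, imidazole, DMF, rt
Reagents that add atoms: tert-butyldimethylsilyl chloride, CC(C)(C)[Si](C)(C)Cl
Why: Standard silylation of a primary alcohol, needed so that only the carboxylic acid reacts in the later Mitsunobu step.

Step 11
Reactants: 18 ethyl (2E,4E,6R)-6-{[(tert-butyldimethylsilyl)oxy]methyl}octa-2,4-dienoate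
Product: 19 (2E,4E,6R)-6-{[(tert-butyldimethylsilyl)oxy]methyl}octa-2,4-dienoic acid
Conditions: LiOH, THF/MeOH/H2O, rt; then dilute HCl to pH 4, 0 °C
Reagents that add atoms: lithium hydroxide, [Li+].[OH-]
Why: Saponification of the ethyl ester leaves the primary silyl ether, the diene geometry and the remote stereocentre untouched.

Step 12
Reactants: 14 (4aR,5R,6R)-6-hydroxy-4a,5-dimethyl-4,4a,5,6-tetrahydronaphthalen-2(3H)-one; 19 (2E,4E,6R)-6-{[(tert-butyldimethylsilyl)oxy]methyl}octa-2,4-dienoic acid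
Product: 20 (4aR,5R,6S)-4a,5-dimethyl-2-oxo-2,3,4,4a,5,6-hexahydronaphthalen-6-yl (2E,4E,6R)-6-{[(tert-butyldimethylsilyl)oxy]methyl}octa-2,4-dienoate
Conditions: PPh3, i-PrO2C–N=N–CO2i-Pr (DIAD), toluene, 0 °C to rt
Reagents that add atoms: none
Why: Mitsunobu esterification displaces the alkoxyphosphonium ion by the carboxylate in an SN2 step, so it attaches the side chain and inverts C3 to the all-cis C3/C4/C5 arrangement of the target in one operation.

Step 13
Reactants: 20 (4aR,5R,6S)-4a,5-dimethyl-2-oxo-2,3,4,4a,5,6-hexahydronaphthalen-6-yl (2E,4E,6R)-6-{[(tert-butyldimethylsilyl)oxy]methyl}octa-2,4-dienoate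
Product: 22 (3RS,4aR,5R,6S)-3-hydroxy-4a,5-dimethyl-2-oxo-2,3,4,4a,5,6-hexahydronaphthalen-6-yl (2E,4E,6R)-6-{[(tert-butyldimethylsilyl)oxy]methyl}octa-2,4-dienoate, via sodium enolate 21 (not isolated)
Conditions: NaN(SiMe3)2 (1.05 equiv), THF, −78 °C; then 2-(benzenesulfonyl)-3-phenyloxaziridine, −78 °C; aq. NH4Cl
Reagents that add atoms: 2-(benzenesulfonyl)-3-phenyloxaziridine, O=S(=O)(c1ccccc1)N1OC1c1ccccc1
Why: The hindered amide base should remove a C7 proton, the kinetically favoured α′ site of the dienone, and the cross-conjugated sodium enolate is oxidised by the N-sulfonyloxaziridine (Davis hydroxylation); the configuration of the new carbinol carbon is irrelevant because the next step destroys it.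

Step 14
Reactants: 22 (3RS,4aR,5R,6S)-3-hydroxy-4a,5-dimethyl-2-oxo-2,3,4,4a,5,6-hexahydronaphthalen-6-yl (2E,4E,6R)-6-{[(tert-butyldimethylsilyl)oxy]methyl}octa-2,4-dienoate
Product: 24 (4aS,5R,6S)-3-hydroxy-4a,5-dimethyl-2-oxo-2,4a,5,6-tetrahydronaphthalen-6-yl (2E,4E,6R)-6-{[(tert-butyldimethylsilyl)oxy]methyl}octa-2,4-dienoate, via 1,2-diketone 23 (not isolated)
Conditions: Dess–Martin periodinane, NaHCO3, CH2Cl2, 0 °C to rt
Reagents that add atoms: none
Why: Dess–Martin oxidation of the α-hydroxy ketone gives the 1,2-diketone, which should enolise spontaneously toward C6 to the conjugated diosphenol of ring B.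

Step 15
Reactants: 24 (4aS,5R,6S)-3-hydroxy-4a,5-dimethyl-2-oxo-2,4a,5,6-tetrahydronaphthalen-6-yl (2E,4E,6R)-6-{[(tert-butyldimethylsilyl)oxy]methyl}octa-2,4-dienoate
Product: 25 septeremophilane E
Conditions: HF·pyridine, pyridine, THF, 0 °C
Reagents that add atoms: none
Why: Fluoride-mediated cleavage of the primary silyl ether should leave the dienoate ester, the diosphenol and the diene geometry intact.

**Compound list**

1 | (Z)-2-bromobut-2-ene | C/C=C(/C)Br | starting material
2 | (E)-but-2-en-2-yllithium | C/C=C(/C)[Li] | intermediate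
3 | lithium [(E)-but-2-en-2-yl](chloromethyl)(pinacolato)borate | [Li+].C/C=C(/C)[B-]1(CCl)OC(C)(C)C(C)(C)O1 | intermediate
4 | (Z)-4,4,5,5-tetramethyl-2-(2-methylbut-2-en-1-yl)-1,3,2-dioxaborolane | C/C=C(/C)CB1OC(C)(C)C(C)(C)O1 | intermediate
5 | ethyl (Z)-3-iodoprop-2-enoate | CCOC(=O)/C=C\I | starting material
6 | {[(Z)-1-ethoxy-3-iodoprop-2-en-1-yl]oxy}bis(2-methylpropyl)alumane | CCOC(O[Al](CC(C)C)CC(C)C)/C=C\I | intermediate
7 | (Z)-3-iodoprop-2-enal | O=C/C=C\I | intermediate
8 | 2-{[(1Z,3S,4R)-1-iodo-4,5-dimethylhexa-1,5-dien-3-yl]oxy}-4,4,5,5-tetramethyl-1,3,2-dioxaborolane | I/C=C\[C@@H](OB1OC(C)(C)C(C)(C)O1)[C@H](C)C(C)=C | intermediate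
9 | (1Z,3S,4R)-1-iodo-4,5-dimethylhexa-1,5-dien-3-ol | I/C=C\[C@@H](O)[C@H](C)C(C)=C | intermediate
10 | tert-butyl{[(1Z,3S,4R)-1-iodo-4,5-dimethylhexa-1,5-dien-3-yl]oxy}dimethylsilane | I/C=C\[C@@H](O[Si](C)(C)C(C)(C)C)[C@H](C)C(C)=C | intermediate
11 | tert-butyl{[(1Z,3S,4R)-1-iodo-4-(1-methylcyclopropyl)pent-1-en-3-yl]oxy}dimethylsilane | I/C=C\[C@@H](O[Si](C)(C)C(C)(C)C)[C@H](C)C1(C)CC1 | intermediate
12 | tert-butyldimethyl{[(3Z,5R,6R)-6-(1-methylcyclopropyl)hept-3-en-1-yn-5-yl]oxy}silane | C#C/C=C\[C@@H](O[Si](C)(C)C(C)(C)C)[C@H](C)C1(C)CC1 | intermediate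
13 | (4aR,5R,6R)-6-[(tert-butyldimethylsilyl)oxy]-4a,5-dimethyl-4,4a,5,6-tetrahydronaphthalen-2(3H)-one | CC(C)(C)[Si](C)(C)O[C@@H]1C=CC2=CC(=O)CC[C@]2(C)[C@H]1C | intermediate
14 | (4aR,5R,6R)-6-hydroxy-4a,5-dimethyl-4,4a,5,6-tetrahydronaphthalen-2(3H)-one | O[C@@H]1C=CC2=CC(=O)CC[C@]2(C)[C@H]1C | intermediate
15 | butanal | CCCC=O | starting material
16 | (S)-2-(hydroxymethyl)butanal | CC[C@@H](CO)C=O | intermediate
17 | ethyl (2E,4E,6R)-6-(hydroxymethyl)octa-2,4-dienoate | CC[C@H](/C=C/C=C/C(=O)OCC)CO | intermediate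
18 | ethyl (2E,4E,6R)-6-{[(tert-butyldimethylsilyl)oxy]methyl}octa-2,4-dienoate | CC[C@H](/C=C/C=C/C(=O)OCC)CO[Si](C)(C)C(C)(C)C | intermediate
19 | (2E,4E,6R)-6-{[(tert-butyldimethylsilyl)oxy]methyl}octa-2,4-dienoic acid | CC[C@H](/C=C/C=C/C(=O)O)CO[Si](C)(C)C(C)(C)C | intermediate
20 | (4aR,5R,6S)-4a,5-dimethyl-2-oxo-2,3,4,4a,5,6-hexahydronaphthalen-6-yl (2E,4E,6R)-6-{[(tert-butyldimethylsilyl)oxy]methyl}octa-2,4-dienoate | CC[C@H](/C=C/C=C/C(=O)O[C@H]1C=CC2=CC(=O)CC[C@]2(C)[C@H]1C)CO[Si](C)(C)C(C)(C)C | intermediate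
21 | sodium 2-enolate of 20 (ring B C7=C8–ONa) | CC[C@H](/C=C/C=C/C(=O)O[C@H]1C=CC2=CC(O[Na])=CC[C@]2(C)[C@H]1C)CO[Si](C)(C)C(C)(C)C | intermediate
22 | (3RS,4aR,5R,6S)-3-hydroxy-4a,5-dimethyl-2-oxo-2,3,4,4a,5,6-hexahydronaphthalen-6-yl (2E,4E,6R)-6-{[(tert-butyldimethylsilyl)oxy]methyl}octa-2,4-dienoate (both C3 epimers serve) | CC[C@H](/C=C/C=C/C(=O)O[C@H]1C=CC2=CC(=O)C(O)C[C@]2(C)[C@H]1C)CO[Si](C)(C)C(C)(C)C | intermediate
23 | (4aR,5R,6S)-4a,5-dimethyl-2,3-dioxo-2,3,4,4a,5,6-hexahydronaphthalen-6-yl (2E,4E,6R)-6-{[(tert-butyldimethylsilyl)oxy]methyl}octa-2,4-dienoate | CC[C@H](/C=C/C=C/C(=O)O[C@H]1C=CC2=CC(=O)C(=O)C[C@]2(C)[C@H]1C)CO[Si](C)(C)C(C)(C)C | intermediate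
24 | (4aS,5R,6S)-3-hydroxy-4a,5-dimethyl-2-oxo-2,4a,5,6-tetrahydronaphthalen-6-yl (2E,4E,6R)-6-{[(tert-butyldimethylsilyl)oxy]methyl}octa-2,4-dienoate | CC[C@H](/C=C/C=C/C(=O)O[C@H]1C=CC2=CC(=O)C(O)=C[C@]2(C)[C@H]1C)CO[Si](C)(C)C(C)(C)C | intermediate
25 | septeremophilane E, (4aS,5R,6S)-3-hydroxy-4a,5-dimethyl-2-oxo-2,4a,5,6-tetrahydronaphthalen-6-yl (2E,4E,6R)-6-(hydroxymethyl)octa-2,4-dienoate | CC[C@H](/C=C/C=C/C(=O)O[C@H]1C=CC2=CC(=O)C(O)=C[C@]2(C)[C@H]1C)CO | target

**Step count**

Total: 15 steps. Longest linear sequence: 11 steps (5 to 25 through steps 2–8 and 12–15).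

**Steps most likely to fail**

1. Step 7. Oxidative addition of rhodium into the unactivated, fully substituted cyclopropane bond may be too slow, so that alkyne oligomerisation or carbonyl-free closure takes over, and discrimination between the two diastereotopic ring bonds may be incomplete. The fallback sets out from iodide 10 and rejoins at dienone 13. Stille coupling of 10 with (E)-4-(tributylstannyl)but-3-en-2-one (Pd(PPh3)4, CuI, DMF) should give (3E,5Z,7R,8R)-7-[(tert-butyldimethylsilyl)oxy]-8,9-dimethyldeca-3,5,9-trien-2-one F1. t-BuMe2SiOTf/Et3N converts the methyl ketone into the 2-silyloxy tetraene F2. Heating (toluene, 180 °C, sealed tube) should bring about an intramolecular Diels–Alder reaction of the silyloxydiene with the isopropenyl group through a trans-fused transition state with C4-methyl and C3-silyloxy equatorial, giving the bicyclic silyl enol ether F3 (its C8a epimers converge). Saegusa–Ito oxidation of F3 (Pd(OAc)2, MeCN) then gives 13.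

2. Step 12. The carboxylate must attack C3 syn to the axial angular methyl, so elimination of the activated alcohol to a triene or allylic transposition may outrun the SN2 inversion. The fallback sets out from alcohol 14 and rejoins at ester 20. Dess–Martin oxidation of 14 gives (4aR,5R)-4a,5-dimethyl-4,4a-dihydronaphthalene-2,6(3H,5H)-dione F4. NaN(SiMe3)2 (1 equiv, THF, −78 °C) masks the ring B ketone as the sodium enolate F5, and i-Bu2AlH added to the same flask should reduce the free C3 ketone from the face away from the angular methyl. Work-up gives the 3,4-cis alcohol (4aR,5R,6S)-6-hydroxy-4a,5-dimethyl-4,4a,5,6-tetrahydronaphthalen-2(3H)-one F6. Yamaguchi esterification of F6 with acid 19 (2,4,6-trichlorobenzoyl chloride, Et3N, then DMAP) gives 20.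

3. Step 13. Deprotonation may stray to the C3 hydrogen or the base may attack the ester, and the enolate may add to the sulfonimine by-product or be oxidised further. The fallback sets out from 20 and rejoins at 22. Soft enolisation (Me3SiOTf, Et3N, CH2Cl2, 0 °C) gives the cross-conjugated trimethylsilyl dienol ether F7. Rubottom oxidation (m-CPBA, NaHCO3, CH2Cl2, −20 °C), selective for the electron-rich silyl enol ether over the electron-poor dienone and dienoate, gives the α-(trimethylsilyloxy) ketone F8. Brief treatment with citric acid in methanol releases 22.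

Further compounds
F1 | step 7 | (3E,5Z,7R,8R)-7-[(tert-butyldimethylsilyl)oxy]-8,9-dimethyldeca-3,5,9-trien-2-one | CC(=O)/C=C/C=C\[C@@H](O[Si](C)(C)C(C)(C)C)[C@H](C)C(C)=C
F2 | step 7 | tert-butyl{[(3E,5Z,7R,8R)-7-[(tert-butyldimethylsilyl)oxy]-8,9-dimethyldeca-1,3,5,9-tetraen-2-yl]oxy}dimethylsilane | C=C(O[Si](C)(C)C(C)(C)C)/C=C/C=C\[C@@H](O[Si](C)(C)C(C)(C)C)[C@H](C)C(C)=C
F3 | step 7 | (4aS,5R,6R)-2,6-bis[(tert-butyldimethylsilyl)oxy]-4a,5-dimethyl-3,4,4a,5,6,8a-hexahydronaphthalene (C8a epimers) | CC(C)(C)[Si](C)(C)O[C@@H]1C=CC2C=C(O[Si](C)(C)C(C)(C)C)CC[C@]2(C)[C@H]1C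
F4 | step 12 | (4aR,5R)-4a,5-dimethyl-4,4a-dihydronaphthalene-2,6(3H,5H)-dione | O=C1C=CC2=CC(=O)CC[C@]2(C)[C@H]1C
F5 | step 12 | sodium 2-enolate of F4 | O=C1C=CC2=CC(O[Na])=CC[C@]2(C)[C@H]1C
F6 | step 12 | (4aR,5R,6S)-6-hydroxy-4a,5-dimethyl-4,4a,5,6-tetrahydronaphthalen-2(3H)-one | O[C@H]1C=CC2=CC(=O)CC[C@]2(C)[C@H]1C
F7 | step 13 | trimethylsilyl dienol ether of 20 | CC[C@H](/C=C/C=C/C(=O)O[C@H]1C=CC2=CC(O[Si](C)(C)C)=CC[C@]2(C)[C@H]1C)CO[Si](C)(C)C(C)(C)C
F8 | step 13 | 3-(trimethylsilyloxy) ketone corresponding to 22 | CC[C@H](/C=C/C=C/C(=O)O[C@H]1C=CC2=CC(=O)C(O[Si](C)(C)C)C[C@]2(C)[C@H]1C)CO[Si](C)(C)C(C)(C)C
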